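## Retrosynthetic overview
1. Ring D is formed last. C16–O of a bromosphaerol-type tricycle is ionised, C16 is captured by C2 of the C1=C2 alkene, C3 shifts from C2 to C1 (Wagner–Meerwein), and water enters exo at C2.
2. The C11 carbinol comes from Markovnikov hydration of the C11=C17 exocyclic alkene left by the preceding cyclisation.
3. Rings A and B are formed together by transannular bromonium cyclisation (C8–C9 bond) of an (E,E)-cyclodeca-1,5-diene trans-fused to ring C (germacrane→eudesmane logic).
4. Ring C and the ten-membered ring are formed together by a catalytic enantioselective Diels–Alder macrobicyclisation of an acyclic C20 pentaenal (C5–C10 and C3–C4 bonds).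
5. The pentaenal comes from geranyl acetate, a C3 acetal Grignard reagent, allylphosphonate and isobutyraldehyde. Ring order: C plus ten-membered ring, then A+B, then D.

Assumption (locants): sphaerane-type numbering is used for all C20 compounds. Ring C is C1=C2–C3–C4(iPr)–C5(C16)–C10, ring B is C5–C6–C7–C8(C15H3)–C9–C10, ring A is C8–C9–C11(C17H3)–C12–C13–C14, and β is the face of C15.

## Route

Step 1
Reactants: 1 geranyl acetate
Product: 2 (2E,6E)-8-hydroxy-3,7-dimethylocta-2,6-dien-1-yl acetate
Conditions: SeO2 (0.1 equiv), t-BuOOH (2 equiv), salicylic acid (0.1 equiv), CH2Cl2, rt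
Reagents that add atoms: tert-butyl hydroperoxide CC(C)(C)OO
Why: Catalytic SeO2 allylic oxidation (ene then [2,3]-shift) attacks the more electron-rich distal trisubstituted alkene and oxidises only its E-methyl group, so the 6E geometry is kept and no stereocentre is formed.

Step 2
Reactants: 2 (2E,6E)-8-hydroxy-3,7-dimethylocta-2,6-dien-1-yl acetate
Product: 3 (2E,6E)-8-bromo-3,7-dimethylocta-2,6-dien-1-yl acetate
Conditions: CBr4, PPh3, CH2Cl2, 0 °C
Reagents that add atoms: carbon tetrabromide BrC(Br)(Br)Br
Why: The Appel bromination is an SN2 displacement at the primary allylic carbon under neutral conditions, so there is no allylic shift and the acetate survives.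

Step 3
Reactants: 3 (2E,6E)-8-bromo-3,7-dimethylocta-2,6-dien-1-yl acetate; 4 [2-(1,3-dioxolan-2-yl)ethyl]magnesium bromide
Product: 5 (2E,6E)-10-(1,3-dioxolan-2-yl)-3,7-dimethyldeca-2,6-dien-1-yl acetate
Conditions: 4 (1.3 equiv), Li2CuCl4 (5 mol %), THF, −78 → −20 °C
Reagents that add atoms: [2-(1,3-dioxolan-2-yl)ethyl]magnesium bromide (4) Br[Mg]CCC1OCCO1
Why: The Kochi-type copper-catalysed Grignard/allylic bromide coupling is α-selective and retains alkene geometry, and the bromide reacts far faster than the allylic acetate at low temperature, which installs C6, C5 and masked C16.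

Step 4
Reactants: 5 (2E,6E)-10-(1,3-dioxolan-2-yl)-3,7-dimethyldeca-2,6-dien-1-yl acetate
Product: 6 (2E,6E)-10-(1,3-dioxolan-2-yl)-3,7-dimethyldeca-2,6-dien-1-ol
Conditions: K2CO3 (0.2 equiv), MeOH, rt
Reagents that add atoms: none
Why: Base-catalysed transesterification (methanolysis) removes the acetate, and the acetal and both alkenes are inert to it.

Step 5
Reactants: 6 (2E,6E)-10-(1,3-dioxolan-2-yl)-3,7-dimethyldeca-2,6-dien-1-ol
Product: 7 (2E,6E)-10-(1,3-dioxolan-2-yl)-3,7-dimethyldeca-2,6-dienal
Conditions: Cu(MeCN)4OTf, bpy, TEMPO, N-methylimidazole (5 mol % each), air, MeCN, rt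
Reagents that add atoms: none
Why: Cu/TEMPO aerobic oxidation converts the primary allylic alcohol to the enal without E/Z isomerisation or acetal cleavage.

Step 6
Reactants: 7 (2E,6E)-10-(1,3-dioxolan-2-yl)-3,7-dimethyldeca-2,6-dienal; 8 diethyl allylphosphonate
Product: 9 2-[(4E,8E,10E)-4,8-dimethyltrideca-4,8,10,12-tetraen-1-yl]-1,3-dioxolane
Conditions: 8, n-BuLi, THF–HMPA, −78 °C → rt
Reagents that add atoms: diethyl allylphosphonate (8) C=CCP(=O)(OCC)OCC
Why: Horner–Wadsworth–Emmons olefination with the α-lithiated allylphosphonate gives the E-configured C10=C1 bond and so the terminal C10=C1–C2=C3 diene conjugated with C9=C11.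

Step 7
Reactants: 9 2-[(4E,8E,10E)-4,8-dimethyltrideca-4,8,10,12-tetraen-1-yl]-1,3-dioxolane; 10 isobutyraldehyde
Product: 12 (2E,5E,9E,11E)-5,9-dimethyl-2-(2-methylpropylidene)tetradeca-5,9,11,13-tetraenal, via tetraenal 11 (not isolated)
Conditions: 1 M HCl, THF, rt; extract, crude; then 10 (5 equiv), pyrrolidine/AcOH (20 mol %), CH2Cl2, 35 °C
Reagents that add atoms: water O; isobutyraldehyde (10) CC(C)C=O
Why: Acetal hydrolysis is followed by an amine-catalysed crossed aldol condensation in which excess isobutyraldehyde can only be a productive acceptor (its own aldol cannot dehydrate), and the thermodynamic E-enal places iPr trans to CHO.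

Step 8
Reactants: 12 (2E,5E,9E,11E)-5,9-dimethyl-2-(2-methylpropylidene)tetradeca-5,9,11,13-tetraenal
Product: 13 (1S,4E,8E,10S,14S)-4,8-dimethyl-14-(propan-2-yl)bicyclo[8.4.0]tetradeca-4,8,11-triene-1-carbaldehyde
Conditions: (S)-o-tolyl oxazaborolidine from (S)-diphenylprolinol·Tf2NH (20 mol %), CH2Cl2 (0.002 M), −60 → −20 °C; keep product below 30 °C
Reagents that add atoms: none
Why: This is a type-1 intramolecular Diels–Alder macrobicyclisation (known for farnesyl-derived trienals closing an eleven-membered ring under cationic oxazaborolidine catalysis) in which the 1-substituted diene and α-branched enal are ortho-matched (C10 to C5), the E-enal keeps iPr trans to CHO, the CHO-endo/tether-exo transition state puts C9 cis to CHO (trans fusion), and the catalyst leaves only the C5 Re face open, so C4, C5 and C10 are set together.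

Step 9
Reactants: 13 (1S,4E,8E,10S,14S)-4,8-dimethyl-14-(propan-2-yl)bicyclo[8.4.0]tetradeca-4,8,11-triene-1-carbaldehyde
Product: 14 14β-bromosphaera-1,11(17)-dien-16-al
Conditions: NBS (1.05 equiv), CH2Cl2–HFIP 9:1, −40 °C
Reagents that add atoms: N-bromosuccinimide O=C1CCC(=O)N1Br
Why: In this transannular bromonium cyclisation of the germacradiene→eudesmane type (as with NBS on trans-fused germacranolides), Br+ adds from the periphery to C14 of the strained, less hindered C8=C14 alkene, C9 attacks C8 across the ring in the chair–chair conformer fixed by the trans C5/C10 fusion (giving equatorial 14β-Br, 8β-CH3 and 9α-H anti to 10β-H), and the C11 cation loses its most accessible proton (C17–H) to succinimide.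

Step 10
Reactants: 14 14β-bromosphaera-1,11(17)-dien-16-al
Product: 16 14β-bromosphaer-1-ene-11β,16-diol, via organomercurial 15 (not isolated)
Conditions: Hg(OAc)2 (1.05 equiv), THF–H2O 1:1, 0 °C; then 3 M NaOH, NaBH4, 0 °C
Reagents that add atoms: water O; mercury(II) acetate CC(=O)O[Hg]OC(C)=O (atoms only in 15)
Why: In this oxymercuration–demercuration the 1,1-disubstituted alkene reacts much faster than the cis-1,2-disubstituted ring alkene, Hg binds on the open α face and water adds anti (axially, β) at C11, the reversible addition also favours equatorial CH2HgOAc (no syn-pentane clash with C15), and NaBH4 then cleaves C–Hg and reduces the aldehyde in the same pot.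

Step 11
Reactants: 16 14β-bromosphaer-1-ene-11β,16-diol
Product: 18 target CNP0317598.2, via neopentyl triflate 17 (not isolated)
Conditions: Tf2O (1.05 equiv), 2,6-lutidine (3 equiv), CH2Cl2, −78 °C; then HFIP–H2O 4:1, 45 °C
Reagents that add atoms: water O; triflic anhydride O=S(=O)(OS(=O)(=O)C(F)(F)F)C(F)(F)F (atoms only in 17)
Why: Proposed new method: only the primary alcohol is triflated at −78 °C; the neopentyl C16 cannot be attacked by solvent, and the trans-diaxial iPr/CH2OTf pair pushes ring C toward a boat that holds axial C16 under C2, so ionisation in buffered HFIP is assisted by the C1=C2 π bond (π-route to a 2-norbornyl cation, the laboratory counterpart of α-terpinyl→bornyl closure); the bridged C1/C2 cation undergoes the Wagner–Meerwein shift of C3 from C2 to C1 and water attacks anti to C3 at the less hindered C2, giving the exo alcohol as in camphene→isobornyl chemistry, which fixes C1 and C2; the closest known types are π-participated sulfonate solvolysis and norbornyl Wagner–Meerwein rearrangement.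

## Compound list
1 | geranyl acetate | CC(C)=CCC/C(C)=C/COC(C)=O | starting material
2 | (2E,6E)-8-hydroxy-3,7-dimethylocta-2,6-dien-1-yl acetate | OC/C(C)=C/CC/C(C)=C/COC(C)=O | intermediate
3 | (2E,6E)-8-bromo-3,7-dimethylocta-2,6-dien-1-yl acetate | BrC/C(C)=C/CC/C(C)=C/COC(C)=O | intermediate
4 | [2-(1,3-dioxolan-2-yl)ethyl]magnesium bromide (commercial THF solution) | Br[Mg]CCC1OCCO1 | starting material
5 | (2E,6E)-10-(1,3-dioxolan-2-yl)-3,7-dimethyldeca-2,6-dien-1-yl acetate | O1CCOC1CCC/C(C)=C/CC/C(C)=C/COC(C)=O | intermediate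
6 | (2E,6E)-10-(1,3-dioxolan-2-yl)-3,7-dimethyldeca-2,6-dien-1-ol | O1CCOC1CCC/C(C)=C/CC/C(C)=C/CO | intermediate
7 | (2E,6E)-10-(1,3-dioxolan-2-yl)-3,7-dimethyldeca-2,6-dienal | O1CCOC1CCC/C(C)=C/CC/C(C)=C/C=O | intermediate
8 | diethyl allylphosphonate | C=CCP(=O)(OCC)OCC | starting material
9 | 2-[(4E,8E,10E)-4,8-dimethyltrideca-4,8,10,12-tetraen-1-yl]-1,3-dioxolane | O1CCOC1CCC/C(C)=C/CC/C(C)=C/C=C/C=C | intermediate
10 | isobutyraldehyde | CC(C)C=O | starting material
11 | (5E,9E,11E)-5,9-dimethyltetradeca-5,9,11,13-tetraenal (not isolated) | O=CCCC/C(C)=C/CC/C(C)=C/C=C/C=C | intermediate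
12 | (2E,5E,9E,11E)-5,9-dimethyl-2-(2-methylpropylidene)tetradeca-5,9,11,13-tetraenal (iPr trans to CHO) | CC(C)/C=C(/C=O)CC/C(C)=C/CC/C(C)=C/C=C/C=C | intermediate
13 | cyclohexene trans-fused at C5–C10 to an (E,E)-cyclodeca-1,5-diene; 4β-iPr, 5α-CHO, 10β-H (1S,10S,14S in bicyclo[8.4.0] numbering) | CC(C)[C@@H]1CC=C[C@H]2/C=C(C)/CC/C=C(C)/CC[C@@]21C=O | intermediate
14 | 14β-bromosphaera-1,11(17)-dien-16-al; trans-anti-trans tricycle, 4β-iPr, 5α-CHO, 8β-CH3, 9α-H, 10β-H, equatorial Br | CC(C)[C@@H]1CC=C[C@H]2[C@H]3[C@](C)(CC[C@@]21C=O)[C@@H](Br)CCC3=C | intermediate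
15 | 17-(acetoxymercurio)-14β-bromo-11β-hydroxysphaer-1-en-16-al (not isolated) | CC(C)[C@@H]1CC=C[C@H]2[C@H]3[C@](C)(CC[C@@]21C=O)[C@@H](Br)CC[C@@]3(C[Hg]OC(C)=O)O | intermediate
16 | 14β-bromosphaer-1-ene-11β,16-diol (axial 11β-OH, equatorial C17H3, axial 5α-CH2OH) | CC(C)[C@@H]1CC=C[C@H]2[C@H]3[C@](C)(CC[C@@]21CO)[C@@H](Br)CC[C@@]3(C)O | intermediate
17 | 16-O-triflate of 16 (not isolated) | CC(C)[C@@H]1CC=C[C@H]2[C@H]3[C@](C)(CC[C@@]21COS(=O)(=O)C(F)(F)F)[C@@H](Br)CC[C@@]3(C)O | intermediate
18 | target CNP0317598.2; norbornane from new C16–C2 and C1–C3 bonds, exo 2-OH, exo iPr, 14β-Br, 11β-OH | CC(C)[C@@H]1C[C@@H]2[C@H]3[C@H]4[C@](C)(CC[C@@]31C[C@H]2O)[C@@H](Br)CC[C@@]4(C)O | target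

## Step count and risks
Total step count: 11. Longest linear sequence: 11 steps, from geranyl acetate (1).

**Step 8 (Diels–Alder macrobicyclisation).**
- Risk: the β-isopropyl enal is a sluggish dienophile, and a strained ten-membered ring must close below the Cope threshold.
- Fallback: use an ionic Diels–Alder reaction with a covalently bound auxiliary. It sets out from 12 and returns at 13. Acetalisation of 12 with the anti-pentane-2,4-diol enantiomer appropriate for 13 (PPTS, benzene, water removal) gives the trans-4,6-dimethyl-1,3-dioxane acetal of 12 F1. Catalytic TfOH in CH2Cl2 at −78 °C opens it to a vinyl oxocarbenium ion. This is a far stronger dienophile, and its face is controlled by the tethered alkoxy chain. It closes to the bicyclic Diels–Alder acetal F2. Wet acetone/PPTS hydrolysis then gives 13.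

**Step 10 (hydration at C11).**
- Risk: water must enter axially next to the C15 methyl, and Hg(II) must ignore C1=C2.
- Fallback: use halohydrin/epoxide chemistry, whose chemoselectivity rests on alkene nucleophilicity rather than sterics. It sets out from 14 and returns at 16. NIS in THF–H2O at 0 °C adds I+ to the more nucleophilic 1,1-disubstituted alkene from the α face and water from the β face, giving the 17-iodo-11β-hydroxy aldehyde F3. Excess LiEt3BH reduces the aldehyde, closes the alkoxide onto C17 to the 11β,17-spiro-epoxide alcohol F4, and opens this at the CH2 terminus to the methyl carbinol 16. The neopentyl equatorial C14–Br is not touched.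

**Step 11 (π-cyclisation/Wagner–Meerwein cascade).**
- Risk: σ-migration (ring expansion) from the neopentyl triflate may outrun π-participation.
- Fallback: reach the same bridged cation by protonolysis of a strained cyclopropane. It sets out from 16 and returns at 18. TEMPO/PhI(OAc)2 oxidises only the primary alcohol to the 11β-hydroxy-16-aldehyde F5. TsNHNH2 gives its N-tosylhydrazone F6. NaH, then Rh2(OAc)4 in toluene at 80 °C, generates the C16 carbene, which adds to the C1=C2 bond lying beneath it to give the C16–C1–C2 cyclopropane F7. Dilute HClO4 in aqueous THF protonates C16 and breaks the C16–C1 bond, which is shared by the three- and four-membered rings. This gives the C1 norbornyl cation, which shifts and takes up water at C2 to give 18.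

## Further compounds
F1 | step 8 | trans-4,6-dimethyl-1,3-dioxane acetal of 12 (structures F1 and F2 do not show the hand of the auxiliary) | CC1CC(C)OC(O1)/C(=C/C(C)C)CC/C(C)=C/CC/C(C)=C/C=C/C=C
F2 | step 8 | bicyclic Diels–Alder acetal (13 with CHO as the chiral dioxane) | CC(C)[C@@H]1CC=C[C@H]2/C=C(C)/CC/C=C(C)/CC[C@@]21C3OC(C)CC(C)O3
F3 | step 10 | 14β-bromo-11β-hydroxy-17-iodosphaer-1-en-16-al | CC(C)[C@@H]1CC=C[C@H]2[C@H]3[C@](C)(CC[C@@]21C=O)[C@@H](Br)CC[C@@]3(CI)O
F4 | step 10 | 14β-bromo-11β,17-epoxysphaer-1-en-16-ol | CC(C)[C@@H]1CC=C[C@H]2[C@H]3[C@](C)(CC[C@@]21CO)[C@@H](Br)CC[C@]34CO4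
F5 | step 11 | 14β-bromo-11β-hydroxysphaer-1-en-16-al | CC(C)[C@@H]1CC=C[C@H]2[C@H]3[C@](C)(CC[C@@]21C=O)[C@@H](Br)CC[C@@]3(C)O
F6 | step 11 | N-tosylhydrazone of F5 | CC(C)[C@@H]1CC=C[C@H]2[C@H]3[C@](C)(CC[C@@]21/C=N/NS(=O)(=O)c4ccc(C)cc4)[C@@H](Br)CC[C@@]3(C)O
F7 | step 11 | cyclopropane with C16 bonded to C5, C1 and C2 on the α face | CC(C)[C@@H]1C[C@@H]4[C@@H]5[C@H]2[C@H]3[C@](C)(CC[C@@]21[C@H]45)[C@@H](Br)CC[C@@]3(C)O
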